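**Retrosynthetic overview**

1. Locants: carbocycle C1(CH3)=C2, C3, C4, C5(C17)=C6, C7, C8, C9(C16), C10 (ether CH), C11, C12 (bears C15 = CMe2–O–C10), C13, C14. The endgame is desulfonylation, desilylation, MnO2 oxidation of C17 to the enal and acylation of C16–OH with Meldrum's acid.
2. Key disconnection: the C13–C14 sp3–sp3 bond of the 14-membered carbocycle, which joins the CH2 on tetrahydrofuran stereocentre C12 to the CH2 allylic to the Z-C1=C2 olefin. It is made from a C13 phenylsulfonyl carbanion and a C14 (Z)-allylic bromide.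
3. Seco chain: C5=C6 by Horner–Wadsworth–Emmons olefination (C6 aldehyde plus a C2–C5/C17 phosphonoacetate); Z-C1=C2 by Wittig reaction of a carboxybutyl ylide with silyloxyacetone.
4. Tetrahydrofuran: C15–O by alkoxymercuration of a C12 isopropenyl group with C10–OH; C9/C10 by Evans syn aldol; C12 by Rh-catalysed conjugate addition of isopropenyl to furan-2(5H)-one, the lactone then being opened at C13 by thiophenolate.
5. Ring order: tetrahydrofuran first (step 9), 14-membered carbocycle second (step 20).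

Key step: step 20

Assumption: (R)-BINAP is taken to deliver the (R)-lactone 3 by the usual enantioface model for cyclic enones and unsaturated lactones, and 5-(benzyloxy)pentanoic acid is taken as a catalogue compound.

**Route**

Step 1
Reactants: 1 furan-2(5H)-one; 2 potassium isopropenyltrifluoroborate
Product: 3 (R)-4-(prop-1-en-2-yl)dihydrofuran-2(3H)-one
Conditions: [Rh(cod)2]BF4 (3 mol %), (R)-BINAP (3.3 mol %), toluene/H2O 4:1, 100 °C
Reagents that add atoms: none
Why: Hayashi–Miyaura rhodium-catalysed asymmetric conjugate addition of an alkenylboron reagent to an unsaturated lactone, in which the (R)-BINAP complex selects the enantioface of the beta carbon and so should set C12 as R.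

Step 2
Reactants: 3 (R)-4-(prop-1-en-2-yl)dihydrofuran-2(3H)-one
Product: 5 methyl (R)-4-methyl-3-[(phenylsulfanyl)methyl]pent-4-enoate, via sodium carboxylate 4 (not isolated)
Conditions: PhSNa (1.2 equiv), degassed DMF, 110 °C; then MeI, 20 °C
Reagents that add atoms: sodium benzenethiolate [Na+].[S-]c1ccccc1; iodomethane CI
Why: SN2 opening of the gamma-lactone at the O–CH2 carbon (alkyl–oxygen cleavage) by the soft thiolate puts sulfur on C13, and O-methylation of the carboxylate follows in the same flask; C12 is not touched.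

Step 3
Reactants: 5 methyl (R)-4-methyl-3-[(phenylsulfanyl)methyl]pent-4-enoate
Product: 6 methyl (R)-4-methyl-3-[(phenylsulfonyl)methyl]pent-4-enoate
Conditions: (NH4)6Mo7O24·4H2O (5 mol %), 30% H2O2, EtOH, 0 °C to 20 °C
Reagents that add atoms: hydrogen peroxide OO
Why: Molybdate-catalysed peroxide oxidation of a sulfide to the sulfone, which is much faster than epoxidation of the unactivated 1,1-disubstituted olefin.

Step 4
Reactants: 6 methyl (R)-4-methyl-3-[(phenylsulfonyl)methyl]pent-4-enoate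
Product: 7 (R)-4-methyl-3-[(phenylsulfonyl)methyl]pent-4-enal
Conditions: iBu2AlH (1.1 equiv), CH2Cl2, −78 °C; aq. potassium sodium tartrate
Reagents that add atoms: none
Why: Partial reduction of a methyl ester to the aldehyde with iBu2AlH, the aluminium hemiacetal being stable at −78 °C and the sulfone inert.

Step 5
Reactants: 8 5-(benzyloxy)pentanoic acid; 9 (S)-4-benzyl-2-oxazolidinone
Product: 11 (S)-4-benzyl-3-[5-(benzyloxy)pentanoyl]oxazolidin-2-one, via pivalic mixed anhydride 10 (not isolated)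
Conditions: t-BuCOCl, Et3N, THF, −20 °C; then 9, LiCl, −20 °C to 20 °C
Reagents that add atoms: none
Why: N-acylation of the oxazolidinone through the mixed pivalic anhydride, which is attacked at the less hindered carbonyl.

Step 6
Reactants: 11 (S)-4-benzyl-3-[5-(benzyloxy)pentanoyl]oxazolidin-2-one; 7 (R)-4-methyl-3-[(phenylsulfonyl)methyl]pent-4-enal
Product: 13 (S)-4-benzyl-3-[(2S,3R,5R)-2-[3-(benzyloxy)propyl]-3-hydroxy-6-methyl-5-[(phenylsulfonyl)methyl]hept-6-enoyl]oxazolidin-2-one, via dibutylboron Z-enolate 12 (not isolated)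
Conditions: Bu2BOTf, iPr2NEt, CH2Cl2, 0 °C; 7, −78 °C to 0 °C; then pH 7 phosphate buffer, MeOH, 30% H2O2
Reagents that add atoms: none
Why: Evans syn aldol reaction through the Zimmerman–Traxler chair of the Z-boron enolate, in which the (S)-benzyl auxiliary fixes the enolate face and so should set C9 and C10 together as the (2S,3R) syn pair, the remote C12 centre having little influence.

Step 7
Reactants: 13 aldol adduct
Product: 14 (2R,3R,5R)-2-[3-(benzyloxy)propyl]-6-methyl-5-[(phenylsulfonyl)methyl]hept-6-ene-1,3-diol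
Conditions: LiBH4, MeOH (1 equiv), THF, 0 °C
Reagents that add atoms: none
Why: Reductive cleavage of the N-acyl oxazolidinone by LiBH4 to the primary alcohol C16–OH, with the sulfone and olefin unaffected and the auxiliary released.

Step 8
Reactants: 14 diol
Product: 15 (2R,3R,5R)-2-[3-(benzyloxy)propyl]-6-methyl-5-[(phenylsulfonyl)methyl]-1-[(triisopropylsilyl)oxy]hept-6-en-3-ol
Conditions: iPr3SiCl, imidazole, CH2Cl2, 0 °C to 20 °C
Reagents that add atoms: chlorotriisopropylsilane CC(C)[Si](Cl)(C(C)C)C(C)C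
Why: Selective silylation of the primary C16 hydroxyl over the secondary C10 hydroxyl by the bulky silyl chloride.

Step 9
Reactants: 15 silyl ether
Product: 17 (3R,5R)-5-[(2R)-5-(benzyloxy)-1-[(triisopropylsilyl)oxy]pentan-2-yl]-2,2-dimethyl-3-[(phenylsulfonyl)methyl]tetrahydrofuran, via alkylmercury acetate 16 (not isolated)
Conditions: Hg(OAc)2 (1.1 equiv), CH2Cl2, 20 °C; then 3 M NaOH, NaBH4, 0 °C
Reagents that add atoms: none
Why: Intramolecular alkoxymercuration–demercuration, in which the C10 hydroxyl opens the mercurinium ion of the isopropenyl group at C15 in a 5-exo Markovnikov closure and NaBH4 replaces mercury by hydrogen; no free cation arises next to C12, so C10 and C12 keep their configurations and the cis-3,5 relationship follows from them.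

Step 10
Reactants: 17 tetrahydrofuran benzyl ether
Product: 18 (4R)-4-[(2R,4R)-5,5-dimethyl-4-[(phenylsulfonyl)methyl]tetrahydrofuran-2-yl]-5-[(triisopropylsilyl)oxy]pentan-1-ol
Conditions: H2 (1 atm), Pd/C, EtOAc, 20 °C
Reagents that add atoms: none
Why: Hydrogenolysis of the benzyl ether at a stage where no olefin is present, the sulfone and silyl ether being stable.

Step 11
Reactants: 18 primary alcohol
Product: 19 (4R)-4-[(2R,4R)-5,5-dimethyl-4-[(phenylsulfonyl)methyl]tetrahydrofuran-2-yl]-5-[(triisopropylsilyl)oxy]pentanal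
Conditions: Dess–Martin periodinane, CH2Cl2, 0 °C to 20 °C
Reagents that add atoms: none
Why: Dess–Martin oxidation of the primary alcohol to the C6 aldehyde, whose nearest stereocentre (C9) is gamma and cannot epimerise.

Step 12
Reactants: 20 (4-carboxybutyl)triphenylphosphonium bromide; 21 1-[(tert-butyldimethylsilyl)oxy]propan-2-one
Product: 23 (Z)-7-[(tert-butyldimethylsilyl)oxy]-6-methylhept-5-enoic acid, via carboxylate ylide 22 (not isolated)
Conditions: NaN(SiMe3)2 (2.05 equiv), THF, 0 °C; then 21, −78 °C to 20 °C; aq. citric acid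
Reagents that add atoms: none
Why: Wittig olefination of a non-stabilised ylide with an alpha-silyloxy ketone, a combination known to favour the Z-trisubstituted allylic ether, so that C14 should end up cis to C3.

Step 13
Reactants: 23 heptenoic acid
Product: 24 methyl (Z)-7-[(tert-butyldimethylsilyl)oxy]-6-methylhept-5-enoate
Conditions: MeI, K2CO3, DMF, 20 °C
Reagents that add atoms: iodomethane CI
Why: O-alkylation of the carboxylate with iodomethane under conditions that leave the allylic silyl ether intact.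

Step 14
Reactants: 24 methyl ester
Product: 27 methyl (Z)-7-[(tert-butyldimethylsilyl)oxy]-2-(diethoxyphosphoryl)-6-methylhept-5-enoate, via lithium enolate 25 (not isolated), via phosphonite 26 (not isolated)
Conditions: LiN(iPr)2 (1.1 equiv), THF, −78 °C; ClP(OEt)2, −78 °C to 20 °C; then 30% H2O2, 0 °C
Reagents that add atoms: diethyl chlorophosphite CCOP(Cl)OCC; hydrogen peroxide OO
Why: C-phosphinylation of the ester lithium enolate by the trivalent phosphorus chloride followed by oxidation to the phosphonate (the enolate route to alpha-phosphono esters); the new C5 centre is racemic and disappears in step 15.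

Step 15
Reactants: 27 phosphonate; 19 aldehyde
Product: 29 methyl (2E,6R)-2-[(3Z)-5-(tert-butyldimethylsilyloxy)-4-methylpent-3-enyl]-6-[(2R,4R)-5,5-dimethyl-4-(phenylsulfonylmethyl)tetrahydrofuran-2-yl]-7-(triisopropylsilyloxy)hept-2-enoate, via sodium phosphonate 28 (not isolated)
Conditions: NaH (1.2 equiv), 27 (1.3 equiv), THF, 0 °C; then 19, 0 °C to 20 °C
Reagents that add atoms: none
Why: Horner–Wadsworth–Emmons olefination, in which reversible addition and elimination through the less crowded oxaphosphetane should favour the E enoate (CO2Me trans to C7), while the phosphonate anion is too weak a base to deprotonate the sulfone.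

Step 16
Reactants: 29 enoate
Product: 30 (2E,6R)-2-[(3Z)-5-(tert-butyldimethylsilyloxy)-4-methylpent-3-enyl]-6-[(2R,4R)-5,5-dimethyl-4-(phenylsulfonylmethyl)tetrahydrofuran-2-yl]-7-(triisopropylsilyloxy)hept-2-en-1-ol
Conditions: iBu2AlH (2.5 equiv), CH2Cl2, −78 °C to −20 °C
Reagents that add atoms: none
Why: 1,2-Reduction of the conjugated ester to the allylic alcohol C17–OH by iBu2AlH, with silyl ethers and sulfone unchanged.

Step 17
Reactants: 30 allylic alcohol
Product: 31 C17 triisopropylsilyl ether of 30 (C14 OSiMe2t-Bu; C16 and C17 OSi(iPr)3; 1Z,5E,9R,10R,12R)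
Conditions: iPr3SiOTf, 2,6-lutidine, CH2Cl2, −78 °C to 0 °C
Reagents that add atoms: triisopropylsilyl trifluoromethanesulfonate CC(C)[Si](OS(=O)(=O)C(F)(F)F)(C(C)C)C(C)C
Why: Silylation of the primary allylic alcohol with the silyl triflate and a hindered base, so that C17 carries a group more robust than the C14 silyl ether.

Step 18
Reactants: 31 tris-silyl ether
Product: 32 (2Z,6E,10R)-10-[(2R,4R)-5,5-dimethyl-4-(phenylsulfonylmethyl)tetrahydrofuran-2-yl]-2-methyl-11-(triisopropylsilyloxy)-6-[(triisopropylsilyloxy)methyl]undeca-2,6-dien-1-ol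
Conditions: camphorsulfonic acid (10 mol %), MeOH/CH2Cl2 1:1, 0 °C
Reagents that add atoms: none
Why: Acid-catalysed methanolysis, which cleaves the primary tert-butyldimethylsilyl ether far faster than the two triisopropylsilyl ethers.

Step 19
Reactants: 32 C14 allylic alcohol
Product: 34 (3R,5R)-5-[(2R,5E,9Z)-11-bromo-10-methyl-1-(triisopropylsilyloxy)-6-[(triisopropylsilyloxy)methyl]undeca-5,9-dien-2-yl]-2,2-dimethyl-3-(phenylsulfonylmethyl)tetrahydrofuran, via allylic mesylate 33 (not isolated)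
Conditions: MsCl, Et3N, THF, −40 °C; then LiBr, −40 °C to 0 °C
Reagents that add atoms: lithium bromide [Li+].[Br-]
Why: Mesylation followed by SN2 displacement with bromide at the primary allylic carbon, which keeps the Z geometry because no allyl cation is formed.

Step 20
Reactants: 34 bromo sulfone
Product: 36 (1Z,5E,9R,10R,12R)-13-(phenylsulfonyl)-16,17-bis(triisopropylsilyloxy) macrocycle (14-membered carbocycle C1–C14 bridged by the C10–O–C15 ether; C13 epimers), via potassium sulfonyl carbanion 35 (not isolated)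
Conditions: KN(SiMe3)2 (1.5 equiv), THF, −20 °C; 34 added by syringe pump over 8 h, final concentration about 1 mM; NH4Cl quench
Reagents that add atoms: none
Why: KN(SiMe3)2 removes a C13 proton alpha to the sulfone, the only acidic site since C16 and C17 are silyl ethers and no carbonyl is present, and carbanion 35 displaces bromide at the primary allylic carbon C14 by intramolecular SN2 alkylation. The closest known reaction type is the sulfone-carbanion/allylic-halide macrocyclisation used to close 14-membered terpenoid carbocycles, followed by reductive desulfonylation. The carbocycle C1–C14 closes in the 14-exo-tet mode, helped by the cis-3,5-disubstituted 2,2-dimethyltetrahydrofuran, which holds both arms on one face. The only new stereocentre, C13, is not controlled and should form as a mixture of epimers, both of which converge when the sulfone is removed in step 21. The step needs SN2 over SN2′ attack with the Z-C1=C2 geometry retained, which the unhindered primary C14 and the absence of ionising conditions secure, and ring closure ahead of oligomerisation, which slow addition at high dilution secures. After closure the sulfone is homoallylic to C1=C2, so its removal cannot move that double bond.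

Step 21
Reactants: 36 macrocyclic sulfone
Product: 37 (1Z,5E,9R,10R,12R)-16,17-bis(triisopropylsilyloxy) macrocycle (C13 now CH2)
Conditions: 6% Na(Hg), Na2HPO4, MeOH/THF, −20 °C
Reagents that add atoms: none
Why: Reductive desulfonylation by electron transfer from sodium amalgam in buffered methanol, in which both C13 epimers give the same CH2 and the silyl ethers and olefins are untouched.

Step 22
Reactants: 37 bis-silyl ether
Product: 38 (1Z,5E,9R,10R,12R)-16,17-diol macrocycle
Conditions: Bu4NF, THF, 20 °C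
Reagents that add atoms: none
Why: Fluoride-mediated cleavage of both primary triisopropylsilyl ethers.

Step 23
Reactants: 38 diol
Product: 39 (1Z,5E,9R,10R,12R)-16-hydroxy-17-al macrocycle (hydroxy enal)
Conditions: MnO2 (excess), CH2Cl2, 20 °C
Reagents that add atoms: none
Why: MnO2 oxidises only the allylic C17 alcohol, giving the E enal and leaving the saturated primary C16 alcohol.

Step 24
Reactants: 39 hydroxy enal
Product: 40 CNP0170412.1 (target: C16 hydrogen malonate of 39)
Conditions: Meldrum's acid (1.2 equiv), toluene, 90 °C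
Reagents that add atoms: Meldrum's acid CC1(C)OC(=O)CC(=O)O1
Why: Ring-opening acylation of the primary C16 alcohol by Meldrum's acid with loss of acetone gives the malonic half-ester directly, and no base is added so that condensation at the hindered alpha-substituted enal stays slow.

**Compound list**

1 | furan-2(5H)-one | O=C1C=CCO1 | starting material
2 | potassium isopropenyltrifluoroborate | C=C(C)[B-](F)(F)F.[K+] | starting material
3 | (R)-4-(prop-1-en-2-yl)dihydrofuran-2(3H)-one | O=C1C[C@@H](CO1)C(C)=C | intermediate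
4 | sodium (R)-4-methyl-3-[(phenylsulfanyl)methyl]pent-4-enoate | [Na+].[O-]C(=O)C[C@@H](CSc1ccccc1)C(C)=C | intermediate (not isolated)
5 | methyl (R)-4-methyl-3-[(phenylsulfanyl)methyl]pent-4-enoate | COC(=O)C[C@@H](CSc1ccccc1)C(C)=C | intermediate
6 | methyl (R)-4-methyl-3-[(phenylsulfonyl)methyl]pent-4-enoate | COC(=O)C[C@@H](CS(=O)(=O)c1ccccc1)C(C)=C | intermediate
7 | (R)-4-methyl-3-[(phenylsulfonyl)methyl]pent-4-enal | O=CC[C@@H](CS(=O)(=O)c1ccccc1)C(C)=C | intermediate
8 | 5-(benzyloxy)pentanoic acid | OC(=O)CCCCOCc1ccccc1 | starting material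
9 | (S)-4-benzyl-2-oxazolidinone | O=C1N[C@@H](Cc2ccccc2)CO1 | starting material
10 | 5-(benzyloxy)pentanoic pivalic anhydride | CC(C)(C)C(=O)OC(=O)CCCCOCc1ccccc1 | intermediate (not isolated)
11 | (S)-4-benzyl-3-[5-(benzyloxy)pentanoyl]oxazolidin-2-one | O=C1N(C(=O)CCCCOCc2ccccc2)[C@@H](Cc2ccccc2)CO1 | intermediate
12 | dibutylboron (Z)-enolate of 11 | CCCCB(CCCC)O/C(=C\CCCOCc1ccccc1)N1C(=O)OC[C@@H]1Cc1ccccc1 | intermediate (not isolated)
13 | (S)-4-benzyl-3-[(2S,3R,5R)-2-[3-(benzyloxy)propyl]-3-hydroxy-6-methyl-5-[(phenylsulfonyl)methyl]hept-6-enoyl]oxazolidin-2-one | O=C([C@@H](CCCOCc1ccccc1)[C@H](O)C[C@@H](CS(=O)(=O)c1ccccc1)C(C)=C)N1C(=O)OC[C@@H]1Cc1ccccc1 | intermediate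
14 | (2R,3R,5R)-2-[3-(benzyloxy)propyl]-6-methyl-5-[(phenylsulfonyl)methyl]hept-6-ene-1,3-diol | OC[C@@H](CCCOCc1ccccc1)[C@H](O)C[C@@H](CS(=O)(=O)c1ccccc1)C(C)=C | intermediate
15 | (2R,3R,5R)-2-[3-(benzyloxy)propyl]-6-methyl-5-[(phenylsulfonyl)methyl]-1-[(triisopropylsilyl)oxy]hept-6-en-3-ol | CC(C)[Si](OC[C@@H](CCCOCc1ccccc1)[C@H](O)C[C@@H](CS(=O)(=O)c1ccccc1)C(C)=C)(C(C)C)C(C)C | intermediate
16 | alkylmercury acetate: 17 with one C15 methyl as CH2HgOAc (C15 epimers) | CC(C)[Si](OC[C@@H](CCCOCc1ccccc1)[C@H]1C[C@@H](CS(=O)(=O)c2ccccc2)C(C)(C[Hg]OC(C)=O)O1)(C(C)C)C(C)C | intermediate (not isolated)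
17 | (3R,5R)-5-[(2R)-5-(benzyloxy)-1-[(triisopropylsilyl)oxy]pentan-2-yl]-2,2-dimethyl-3-[(phenylsulfonyl)methyl]tetrahydrofuran | CC(C)[Si](OC[C@@H](CCCOCc1ccccc1)[C@H]1C[C@@H](CS(=O)(=O)c2ccccc2)C(C)(C)O1)(C(C)C)C(C)C | intermediate
18 | (4R)-4-[(2R,4R)-5,5-dimethyl-4-[(phenylsulfonyl)methyl]tetrahydrofuran-2-yl]-5-[(triisopropylsilyl)oxy]pentan-1-ol | CC(C)[Si](OC[C@@H](CCCO)[C@H]1C[C@@H](CS(=O)(=O)c2ccccc2)C(C)(C)O1)(C(C)C)C(C)C | intermediate
19 | (4R)-4-[(2R,4R)-5,5-dimethyl-4-[(phenylsulfonyl)methyl]tetrahydrofuran-2-yl]-5-[(triisopropylsilyl)oxy]pentanal | CC(C)[Si](OC[C@@H](CCC=O)[C@H]1C[C@@H](CS(=O)(=O)c2ccccc2)C(C)(C)O1)(C(C)C)C(C)C | intermediate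
20 | (4-carboxybutyl)triphenylphosphonium bromide | OC(=O)CCCC[P+](c1ccccc1)(c1ccccc1)c1ccccc1.[Br-] | starting material
21 | 1-[(tert-butyldimethylsilyl)oxy]propan-2-one | CC(=O)CO[Si](C)(C)C(C)(C)C | starting material
22 | sodium 5-(triphenylphosphoranylidene)pentanoate | [Na+].[O-]C(=O)CCCC=P(c1ccccc1)(c1ccccc1)c1ccccc1 | intermediate (not isolated)
23 | (Z)-7-[(tert-butyldimethylsilyl)oxy]-6-methylhept-5-enoic acid | OC(=O)CCC/C=C(C)\CO[Si](C)(C)C(C)(C)C | intermediate
24 | methyl (Z)-7-[(tert-butyldimethylsilyl)oxy]-6-methylhept-5-enoate | COC(=O)CCC/C=C(C)\CO[Si](C)(C)C(C)(C)C | intermediate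
25 | lithium enolate of 24 | [Li+].[O-]C(OC)=CCC/C=C(C)\CO[Si](C)(C)C(C)(C)C | intermediate (not isolated)
26 | methyl (Z)-7-[(tert-butyldimethylsilyl)oxy]-2-(diethoxyphosphanyl)-6-methylhept-5-enoate | COC(=O)C(CC/C=C(C)\CO[Si](C)(C)C(C)(C)C)P(OCC)OCC | intermediate (not isolated)
27 | methyl (Z)-7-[(tert-butyldimethylsilyl)oxy]-2-(diethoxyphosphoryl)-6-methylhept-5-enoate | COC(=O)C(CC/C=C(C)\CO[Si](C)(C)C(C)(C)C)P(=O)(OCC)OCC | intermediate
28 | sodium salt of 27 (C5 carbanion) | [Na+].COC(=O)[C-](CC/C=C(C)\CO[Si](C)(C)C(C)(C)C)P(=O)(OCC)OCC | intermediate (not isolated)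
29 | methyl (2E,6R)-2-[(3Z)-5-(tert-butyldimethylsilyloxy)-4-methylpent-3-enyl]-6-[(2R,4R)-5,5-dimethyl-4-(phenylsulfonylmethyl)tetrahydrofuran-2-yl]-7-(triisopropylsilyloxy)hept-2-enoate | CC(C)(C)[Si](C)(C)OC/C(C)=C\CC/C(C(=O)OC)=C\CC[C@H](CO[Si](C(C)C)(C(C)C)C(C)C)[C@H]1C[C@@H](CS(=O)(=O)c2ccccc2)C(C)(C)O1 | intermediate
30 | (2E,6R)-2-[(3Z)-5-(tert-butyldimethylsilyloxy)-4-methylpent-3-enyl]-6-[(2R,4R)-5,5-dimethyl-4-(phenylsulfonylmethyl)tetrahydrofuran-2-yl]-7-(triisopropylsilyloxy)hept-2-en-1-ol | CC(C)(C)[Si](C)(C)OC/C(C)=C\CC/C(CO)=C\CC[C@H](CO[Si](C(C)C)(C(C)C)C(C)C)[C@H]1C[C@@H](CS(=O)(=O)c2ccccc2)C(C)(C)O1 | intermediate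
31 | C17 triisopropylsilyl ether of 30 (C14 OSiMe2t-Bu; C16, C17 OSi(iPr)3; 1Z,5E,9R,10R,12R) | CC(C)(C)[Si](C)(C)OC/C(C)=C\CC/C(CO[Si](C(C)C)(C(C)C)C(C)C)=C\CC[C@H](CO[Si](C(C)C)(C(C)C)C(C)C)[C@H]1C[C@@H](CS(=O)(=O)c2ccccc2)C(C)(C)O1 | intermediate
32 | (2Z,6E,10R)-10-[(2R,4R)-5,5-dimethyl-4-(phenylsulfonylmethyl)tetrahydrofuran-2-yl]-2-methyl-11-(triisopropylsilyloxy)-6-[(triisopropylsilyloxy)methyl]undeca-2,6-dien-1-ol | OC/C(C)=C\CC/C(CO[Si](C(C)C)(C(C)C)C(C)C)=C\CC[C@H](CO[Si](C(C)C)(C(C)C)C(C)C)[C@H]1C[C@@H](CS(=O)(=O)c2ccccc2)C(C)(C)O1 | intermediate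
33 | C14 methanesulfonate of 32 | CS(=O)(=O)OC/C(C)=C\CC/C(CO[Si](C(C)C)(C(C)C)C(C)C)=C\CC[C@H](CO[Si](C(C)C)(C(C)C)C(C)C)[C@H]1C[C@@H](CS(=O)(=O)c2ccccc2)C(C)(C)O1 | intermediate (not isolated)
34 | (3R,5R)-5-[(2R,5E,9Z)-11-bromo-10-methyl-1-(triisopropylsilyloxy)-6-[(triisopropylsilyloxy)methyl]undeca-5,9-dien-2-yl]-2,2-dimethyl-3-(phenylsulfonylmethyl)tetrahydrofuran | BrC/C(C)=C\CC/C(CO[Si](C(C)C)(C(C)C)C(C)C)=C\CC[C@H](CO[Si](C(C)C)(C(C)C)C(C)C)[C@H]1C[C@@H](CS(=O)(=O)c2ccccc2)C(C)(C)O1 | intermediate (key-step precursor)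
35 | potassium C13 carbanion of 34 | [K+].BrC/C(C)=C\CC/C(CO[Si](C(C)C)(C(C)C)C(C)C)=C\CC[C@H](CO[Si](C(C)C)(C(C)C)C(C)C)[C@H]1C[C@@H]([CH-]S(=O)(=O)c2ccccc2)C(C)(C)O1 | intermediate (not isolated)
36 | (1Z,5E,9R,10R,12R)-13-(phenylsulfonyl)-16,17-bis(triisopropylsilyloxy) macrocycle, C13 epimers | C/C1=C/CC/C(CO[Si](C(C)C)(C(C)C)C(C)C)=C\CC[C@H](CO[Si](C(C)C)(C(C)C)C(C)C)[C@H]2C[C@@H](C(S(=O)(=O)c3ccccc3)C1)C(C)(C)O2 | intermediate (key-step product)
37 | (1Z,5E,9R,10R,12R)-16,17-bis(triisopropylsilyloxy) macrocycle | C/C1=C/CC/C(CO[Si](C(C)C)(C(C)C)C(C)C)=C\CC[C@H](CO[Si](C(C)C)(C(C)C)C(C)C)[C@H]2C[C@@H](CC1)C(C)(C)O2 | intermediate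
38 | (1Z,5E,9R,10R,12R)-16,17-diol macrocycle | C/C1=C/CC/C(CO)=C\CC[C@H](CO)[C@H]2C[C@@H](CC1)C(C)(C)O2 | intermediate
39 | (1Z,5E,9R,10R,12R)-16-hydroxy-17-al macrocycle | C/C1=C/CC/C(C=O)=C\CC[C@H](CO)[C@H]2C[C@@H](CC1)C(C)(C)O2 | intermediate
40 | CNP0170412.1 | C/C1=C/CC/C(C=O)=C\CC[C@H](COC(=O)CC(=O)O)[C@H]2C[C@@H](CC1)C(C)(C)O2 | target

**Step count and risks**

Total step count: 24. Longest linear sequence: 20 steps (steps 1–4, 6–11, 15–24).

The three steps most likely to fail:

Step 20 (macrocyclisation). Ring closure may lose out to intermolecular alkylation and oligomerisation, to SN2′ attack at C2, or to base-induced loss of HBr from the allylic bromide. The fallback sets out from 24 and 18 and returns at 38. It makes the same C13–C14 bond between the same partners intermolecularly and closes the carbocycle at C5=C6 instead. Methanolysis of 24 (camphorsulfonic acid, MeOH) would give methyl (Z)-7-hydroxy-6-methylhept-5-enoate F1, and CBr4/PPh3 would convert it into methyl (Z)-7-bromo-6-methylhept-5-enoate F2. Alcohol 18 is silylated (t-BuMe2SiCl, imidazole) to the C6 tert-butyldimethylsilyl ether F3. Its C13 lithio sulfone (n-BuLi, THF, −78 °C) is alkylated by F2 to the sulfone ester F4, and Na(Hg)/Na2HPO4 in MeOH removes the sulfone to give the ester F5. Enolate phosphinylation and oxidation as in step 14 give the phosphonate F6. Camphorsulfonic acid in MeOH frees the C6 alcohol F7, and Dess–Martin oxidation gives the aldehyde phosphonate F8. An intramolecular Horner–Wadsworth–Emmons reaction (LiCl, iPr2NEt, MeCN, high dilution) should close the ring to the macrocyclic ester F9. iBu2AlH reduces it to the C17 alcohol F10, and Bu4NF gives diol 38.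

Step 15 (olefination). The alpha-branched phosphonate anion may react sluggishly or give poor E/Z control at the trisubstituted C5=C6 bond. The fallback sets out from 24 and returns at 29, replacing the phosphonate by a stabilised phosphorane. Enolate bromination of 24 (LiN(iPr)2, THF, −78 °C, then CBr4) would give the alpha-bromo ester F11. PPh3 in toluene at 90 °C gives the phosphonium bromide F12, and aqueous NaOH/CH2Cl2 liberates the ylide F13. Wittig reaction of F13 with 19 in toluene at 80 °C should give the E enoate 29.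

Step 24 (malonate half-ester). Meldrum's acid may condense with the enal in a Knoevenagel reaction in competition with acylation of the C16 hydroxyl. The fallback sets out from 39 and returns at 40, using a protected malonate. Esterification of 39 with 3-(allyloxy)-3-oxopropanoic acid (dicyclohexylcarbodiimide, 4-(dimethylamino)pyridine, CH2Cl2, 0 °C) would give the allyl malonate diester F14. Deallylation with Pd(PPh3)4 (zerovalent palladium, catalytic) and sodium 4-methylbenzenesulfinate in THF/MeOH should then release acid 40 under neutral conditions.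

Further compounds
F1 | step 20 | methyl (Z)-7-hydroxy-6-methylhept-5-enoate | COC(=O)CCC/C=C(C)\CO
F2 | step 20 | methyl (Z)-7-bromo-6-methylhept-5-enoate | COC(=O)CCC/C=C(C)\CBr
F3 | step 20 | C6 tert-butyldimethylsilyl ether of 18 | CC(C)[Si](OC[C@@H](CCCO[Si](C)(C)C(C)(C)C)[C@H]1C[C@@H](CS(=O)(=O)c2ccccc2)C(C)(C)O1)(C(C)C)C(C)C
F4 | step 20 | C13-alkylated sulfone ester (C13 epimers, 1Z) | CC(C)[Si](OC[C@@H](CCCO[Si](C)(C)C(C)(C)C)[C@H]1C[C@@H](C(C/C(C)=C\CCCC(=O)OC)S(=O)(=O)c2ccccc2)C(C)(C)O1)(C(C)C)C(C)C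
F5 | step 20 | desulfonylated seco ester (1Z) | CC(C)[Si](OC[C@@H](CCCO[Si](C)(C)C(C)(C)C)[C@H]1C[C@@H](CC/C(C)=C\CCCC(=O)OC)C(C)(C)O1)(C(C)C)C(C)C
F6 | step 20 | seco C5 diethyl phosphonate ester | CC(C)[Si](OC[C@@H](CCCO[Si](C)(C)C(C)(C)C)[C@H]1C[C@@H](CC/C(C)=C\CCC(C(=O)OC)P(=O)(OCC)OCC)C(C)(C)O1)(C(C)C)C(C)C
F7 | step 20 | seco C6 alcohol phosphonate | CC(C)[Si](OC[C@@H](CCCO)[C@H]1C[C@@H](CC/C(C)=C\CCC(C(=O)OC)P(=O)(OCC)OCC)C(C)(C)O1)(C(C)C)C(C)C
F8 | step 20 | seco C6 aldehyde phosphonate | CC(C)[Si](OC[C@@H](CCC=O)[C@H]1C[C@@H](CC/C(C)=C\CCC(C(=O)OC)P(=O)(OCC)OCC)C(C)(C)O1)(C(C)C)C(C)C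
F9 | step 20 | (1Z,5E,9R,10R,12R)-macrocyclic C17 methyl ester, C16 OSi(iPr)3 | C/C1=C/CC/C(C(=O)OC)=C\CC[C@H](CO[Si](C(C)C)(C(C)C)C(C)C)[C@H]2C[C@@H](CC1)C(C)(C)O2
F10 | step 20 | (1Z,5E,9R,10R,12R)-macrocyclic C17 alcohol, C16 OSi(iPr)3 | C/C1=C/CC/C(CO)=C\CC[C@H](CO[Si](C(C)C)(C(C)C)C(C)C)[C@H]2C[C@@H](CC1)C(C)(C)O2
F11 | step 15 | methyl (Z)-2-bromo-7-[(tert-butyldimethylsilyl)oxy]-6-methylhept-5-enoate | COC(=O)C(Br)CC/C=C(C)\CO[Si](C)(C)C(C)(C)C
F12 | step 15 | [(Z)-7-(tert-butyldimethylsilyloxy)-1-methoxy-6-methyl-1-oxohept-5-en-2-yl]triphenylphosphonium bromide | COC(=O)C(CC/C=C(C)\CO[Si](C)(C)C(C)(C)C)[P+](c1ccccc1)(c1ccccc1)c1ccccc1.[Br-]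
F13 | step 15 | methyl (Z)-7-(tert-butyldimethylsilyloxy)-6-methyl-2-(triphenylphosphoranylidene)hept-5-enoate | COC(=O)C(CC/C=C(C)\CO[Si](C)(C)C(C)(C)C)=P(c1ccccc1)(c1ccccc1)c1ccccc1
F14 | step 24 | C16 allyl malonate diester of 39 | C/C1=C/CC/C(C=O)=C\CC[C@H](COC(=O)CC(=O)OCC=C)[C@H]2C[C@@H](CC1)C(C)(C)O2
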